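## Retrosynthetic overview

1. The last bond made is O1–C2 of ring C. Opening it (retro-oxa-Michael) gives the open-chain 2',6'-dihydroxychalcone. The forward closure builds the only ring made in the route, sets the only stereocentre (C2, S), and decides 6-geranyl versus 8-geranyl.
2. The chalcone Cα=Cβ bond comes from a protecting-group-free Claisen–Schmidt condensation of 3-geranylphloroacetophenone with isovanillin.
3. The aryl–CH2 (geranyl) bond comes from C-geranylation of phloroacetophenone with geranyl bromide.
4. Ring order: rings A and B are bought, and ring C is closed last.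

Assumption: the facial sense of the new cyclisation (quinidine-derived catalyst gives 2S) rests on a binding model and is checked on the first run by chiral HPLC and circular dichroism (2S-flavanones show a positive band near 330 nm and a negative band near 290 nm).

## Route

Step 1
Reactants: 1 2,4,6-trihydroxyacetophenone (phloroacetophenone, dried); 2 geranyl bromide [(2E)-1-bromo-3,7-dimethylocta-2,6-diene]
Product: 3 3-geranyl-2,4,6-trihydroxyacetophenone
Conditions: K2CO3 (1.0 equiv), acetone, reflux, 8 h (1.5 equiv of 1 relative to 2)
Reagents that add atoms: none
Why: This is a base-mediated C-alkylation (SN2) of the ambident phloroacetophenone phenoxide, in which the soft allylic bromide is attacked by the very electron-rich ring carbon C3 (C3 and C5 are equivalent, so only one mono-C-alkyl product exists), the E-olefin is untouched, excess 1 holds back double alkylation, and no stereocentre is formed.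

Step 2
Reactants: 3 3-geranyl-2,4,6-trihydroxyacetophenone; 4 isovanillin (3-hydroxy-4-methoxybenzaldehyde)
Product: 6 (E)-3'-geranyl-2',4',6',3-tetrahydroxy-4-methoxychalcone, via β-hydroxyketone aldol adduct 5 (not isolated)
Conditions: 3, LiN(SiMe3)2 (4.2 equiv), THF, −78 → 0 °C, Ar; then 4 (1.2 equiv) pre-lithiated with LiN(SiMe3)2 (1.0 equiv per 4, THF, −78 °C); −78 → 23 °C, 16 h; inverse quench into aq HCl (1 mol/L), 0 °C; rapid SiO2 (0.1% AcOH in eluent), product stored cold
Reagents that add atoms: none
Why: This is a Claisen–Schmidt aldol condensation run on the pre-formed polylithium salt, in which LiN(SiMe3)2 first turns every phenol into its phenoxide (protection in the flask) and then forms the methyl ketone enolate that adds to the non-enolisable aldehyde, E1cB loss of LiOH gives the more stable E-enone, and the fully ionised chalcone cannot ring-close before the cold acidic inverse quench takes it straight to the neutral, slowly cyclising form.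

Step 3
Reactants: 6 (E)-3'-geranyl-2',4',6',3-tetrahydroxy-4-methoxychalcone
Product: 7 (2S)-6-geranyl-5,7-dihydroxy-2-(3-hydroxy-4-methoxyphenyl)chroman-4-one [(2S)-6-geranylhesperetin]
Conditions: 1-[3,5-bis(trifluoromethyl)phenyl]-3-[(9R)-6'-methoxycinchonan-9-yl]thiourea (quinidine-derived, 10 mol%), toluene/CH2Cl2 4:1 (0.05 mol/L), −20 °C, 48–72 h; cold filtration through a short SiO2 pad; recrystallisation
Reagents that add atoms: none
Why: Proposed new method: a site- and enantioselective 6-endo-trig oxa-Michael cycloisomerisation of an unprotected, non-activated 2',6'-dihydroxychalcone under bifunctional tertiary amine–thiourea catalysis; the 2'-OH, buttressed by the neighbouring geranyl group, stays locked to the carbonyl oxygen in a resonance-assisted hydrogen bond, so it is withdrawn as a nucleophile and acts as an internal general acid that lowers the enone LUMO (the job an added ester group does in the known variant); the quinuclidine nitrogen can reach and deprotonate only the unhindered 6'-OH on the vinyl side, and the two thiourea N–H bonds hold the free lone pair of the carbonyl oxygen and then the enolate oxygen; the catalyst therefore bridges O-6' and C=O over one face of the nascent pyranone, fixes one helical twist of the enone with the ring B aryl pseudo-equatorial and away from the quinoline wall, and delivers the phenoxide to the Si face of C-β, which sets C2 as S and gives the 6-geranyl rather than the 8-geranyl skeleton; the apolar medium at −20 °C suppresses both the uncatalysed racemic closure and retro-oxa-Michael racemisation, and the strong flavanone preference of phloroglucinol-type chalcones drives conversion; the closest known reaction types are the cinchona-thiourea-catalysed intramolecular oxa-Michael addition of 2-hydroxyaryl alkylidene β-keto esters (ester-activated, then decarboxylated) and the poorly selective cinchona-base cyclisation of simple 2'-hydroxychalcone.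

## Compound list

1 | 2,4,6-trihydroxyacetophenone (phloroacetophenone) | CC(=O)c1c(O)cc(O)cc1O | starting material
2 | geranyl bromide, (2E)-1-bromo-3,7-dimethylocta-2,6-diene | BrC/C=C(\C)CCC=C(C)C | starting material
3 | 3-geranyl-2,4,6-trihydroxyacetophenone, 1-{3-[(2E)-3,7-dimethylocta-2,6-dienyl]-2,4,6-trihydroxyphenyl}ethanone | CC(=O)c1c(O)cc(O)c(C/C=C(\C)CCC=C(C)C)c1O | intermediate
4 | isovanillin, 3-hydroxy-4-methoxybenzaldehyde | COc1ccc(C=O)cc1O | starting material
5 | racemic aldol adduct, 1-(3-geranyl-2,4,6-trihydroxyphenyl)-3-hydroxy-3-(3-hydroxy-4-methoxyphenyl)propan-1-one (present as its polylithium salt, drawn neutral, not isolated) | COc1ccc(C(O)CC(=O)c2c(O)cc(O)c(C/C=C(\C)CCC=C(C)C)c2O)cc1O | intermediate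
6 | (E)-3'-geranyl-2',4',6',3-tetrahydroxy-4-methoxychalcone | COc1ccc(/C=C/C(=O)c2c(O)cc(O)c(C/C=C(\C)CCC=C(C)C)c2O)cc1O | intermediate
7 | (2S)-6-geranylhesperetin, (2S)-6-[(2E)-3,7-dimethylocta-2,6-dienyl]-5,7-dihydroxy-2-(3-hydroxy-4-methoxyphenyl)chroman-4-one | COc1ccc([C@@H]2CC(=O)c3c(cc(O)c(C/C=C(\C)CCC=C(C)C)c3O)O2)cc1O | target

## Step count

Total step count: 3. Longest linear sequence: 3 steps (1 → 3 → 6 → 7).

## Steps most likely to fail (highest risk first: step 3, step 2, step 1)

**Risk 1, step 3 (the proposed new method).**
- The very acidic 4'-OH may tie up the amine.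
- The ee or the 6-/8-geranyl ratio may be only moderate.
- The facial sense may be opposite to the model. In that case the quinine-derived pseudo-enantiomer of the catalyst is used in the same step.

The fallback uses known chemistry, sets out from 6 and comes back at 7. Chalcone 6 is cyclised without stereocontrol with NaOAc in refluxing EtOH, the classical chalcone–flavanone isomerisation. This gives racemic 6-geranylhesperetin F1 together with the racemic 8-geranyl regioisomer F2, which is removed on silica gel. F1 is then resolved by preparative HPLC on an amylose tris(3,5-dimethylphenylcarbamate) phase, a routine separation for flavanones. The resolution gives 7 and the (2R)-enantiomer F3. F3 is re-equilibrated to F1 under the same NaOAc conditions and recycled.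

**Risk 2, step 2.**
- The tetra-anion of 3 may form incompletely or be poorly soluble.
- Residual amide base can consume 4 as its N-silyl imine.
- Chalcone 6 may partly cyclise on work-up.

The fallback replaces the unprotected polyanion by a protecting-group strategy. It sets out from 3 and 4 and comes back at 6.
- Ketone 3 is treated with MOMCl and iPr2NEt in CH2Cl2 at 0 °C to give 3-geranyl-2-hydroxy-4,6-bis(methoxymethoxy)acetophenone F4. Which ortho-OH stays free does not matter, because all MOM groups are removed before the key step.
- Aldehyde 4 is converted in the same way into 4-methoxy-3-(methoxymethoxy)benzaldehyde F5.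
- A standard KOH, EtOH/H2O, 23 °C Claisen–Schmidt condensation of F4 with F5 gives the tris-MOM chalcone F6.
- Brief treatment of F6 with HCl in MeOH at 23 °C releases 6. Ring closure is slow in acid.

**Risk 3, step 1.**
O-alkylation and double C-alkylation limit the yield to about 40–50%.

The fallback separates the site choice from C–C bond formation. It sets out from 1 and comes back at 3. A Mitsunobu reaction of 1 with geraniol (PPh3, DIAD, THF, 0 °C) etherifies only the non-chelated, most acidic 4-OH and gives 4-O-geranyl-2,6-dihydroxyacetophenone F7. Montmorillonite K10 clay in CH2Cl2 at 0 °C then moves the geranyl group by a formal [1,3]-shift to the adjacent ring carbon. The two ortho positions are equivalent, so 3 is the only C-geranyl product.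

## Further compounds

F1 | step 3 | racemic 6-geranylhesperetin | COc1ccc(C2CC(=O)c3c(cc(O)c(C/C=C(\C)CCC=C(C)C)c3O)O2)cc1O
F2 | step 3 | racemic 8-geranylhesperetin (regioisomer) | COc1ccc(C2CC(=O)c3c(O)cc(O)c(C/C=C(\C)CCC=C(C)C)c3O2)cc1O
F3 | step 3 | (2R)-6-geranylhesperetin | COc1ccc([C@H]2CC(=O)c3c(cc(O)c(C/C=C(\C)CCC=C(C)C)c3O)O2)cc1O
F4 | step 2 | 3-geranyl-2-hydroxy-4,6-bis(methoxymethoxy)acetophenone | CC(=O)c1c(O)c(C/C=C(\C)CCC=C(C)C)c(OCOC)cc1OCOC
F5 | step 2 | 4-methoxy-3-(methoxymethoxy)benzaldehyde | COCOc1cc(C=O)ccc1OC
F6 | step 2 | (E)-3'-geranyl-2'-hydroxy-4-methoxy-3,4',6'-tris(methoxymethoxy)chalcone | COCOc1cc(/C=C/C(=O)c2c(O)c(C/C=C(\C)CCC=C(C)C)c(OCOC)cc2OCOC)ccc1OC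
F7 | step 1 | 4-O-geranyl-2,6-dihydroxyacetophenone | CC(=O)c1c(O)cc(OC/C=C(\C)CCC=C(C)C)cc1O
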